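The left-handed product is what you want from this flask, and the bench rule is to count equivalents: c(partner) at 0.900 M stands against 0.720 M of the two substrates together, a ratio of 1.25, so partner looks like the excess and, with the racemization catalyst turning one hand into the other, the rule promises product from the whole racemate.

in all of them: left-handed substrate 0.36 M; right-handed substrate 0.36 M
- dusk: partner 0.90 M; racemization catalyst 0.36 mM; temperature 70 °C; the very flask that is asked about, followed so far
- midnight: partner 0.90 M; racemization catalyst 0.54 mM; temperature 76 °C; run made earlier
- flask: partner 0.900 M; racemization catalyst 0.36 mM; temperature 70 °C; time 25 h

| run | time / h | left-handed product / % | left-handed substrate / % |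
|---|---|---|---|
| dusk | 4.00 | 40.0 | 15.5 |
| dusk | 8.00 | 46.1 | 10.9 |
| dusk | 12.0 | 48.3 | 11.2 |
| dusk | 15.0 | 48.6 | 10.2 |
| midnight | 3.00 | 42.0 | 14.7 |
| midnight | 6.00 | 46.9 | 13.7 |
| midnight | 10.0 | 47.8 | 13.4 |
| midnight | 12.0 | 47.8 | 13.8 |

(standard deviation of a reading: 1 percentage point)

1. left-handed product, in percent of the left-handed substrate and right-handed substrate together first charged, at 25 h
2. which option adds most left-handed product ("none" when 2 percentage points or less is all one gets) (alpha / gamma / delta / theta / zeta / none)
3. left-handed product present, with what was taken out counted in, in percent of the left-handed substrate and right-handed substrate together first charged, after gamma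
4. left-handed product present, with what was taken out counted in, in percent of the left-handed substrate and right-handed substrate together first charged, after delta

- alpha: at 25 h add partner, 50.0% of the amount charged, then wait 2.0 d
- gamma: at 25 h take out 90% of the left-handed product then present, then wait 2.0 d
- delta: at 25 h raise the temperature by 10 K, then wait 2.0 d
- theta: at 25 h add racemization catalyst, 50.0% of the amount charged, then wait 2.0 d
- zeta: change nothing and wait 2.0 d more

- partner is single-handed; left-handed substrate and right-handed substrate are mirror images of each other, charged as a racemate, each of them at the stated concentration
- left-handed product taken out counts as made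
- additions bring no volume worth counting
- the handed part of partner does not stay in what it makes, so the products of the two hands are mirror images too

But the dusk run, which is this flask followed so far, stands still with left-handed substrate at 11.2% and 10.2% at 12.0 h and 15.0 h. Left-handed substrate and product together reach 58.8%, more than the 50% charged as left-handed, so the hands do interconvert, and I take them as level, with the unread right-handed substrate equal to the left. The two readings added then give a substrate pool of 21.4% of the charge, and product of both hands holds the rest. That gives 62.9% for the delivered share, the part of the charged partner that ended in product of either hand. To take up the racemate the rule needs 80.0% delivered, and the delivered share is less, so here the ratio of charges stops working: I read partner as the limiting reagent, with the remainder lost some other way.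

My own reckoning therefore keeps you near 48.5% at 25 h, and also after gamma and delta, since those bring no partner. Option alpha brings partner worth 62.5% of the charge, more than the pool of 21.4%, but the delivered share was reached in a flask that started with the whole charge of substrate, so I do not carry that share over to the pool, and I expect some of the added partner to be lost and part of the pool to stay. At the left-handed share so far, 61.6%, the whole pool is worth 13 percentage points, and I take that only as a rough size for what alpha adds.

The forecast reads the stop as “a reversible, exothermic equilibrium, not a shortage of partner”: it gives 48.5% at 25 h, close to mine, but it names gamma as best, with 55.7% after gamma and 45.5% after delta.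

The flask gives 49.0% at 25 h, and alpha is best, adding 12 points, while gamma ends at 49.1% and delta at 49.1%.

    partner → decomposed reagent (k = 3.69 × 10⁻⁵ s⁻¹, Ea = 111 kJ mol⁻¹)
    left-handed substrate + racemization catalyst ⇌ right-handed substrate + racemization catalyst, rate k2*[racemization catalyst]*[left-handed substrate] forward; the back reaction follows from the equilibrium constant (k = 0.0852 M⁻¹ s⁻¹, Ea = 69.0 kJ mol⁻¹)
    partner + right-handed substrate → right-handed product (k = 9.35 × 10⁻⁵ M⁻¹ s⁻¹, Ea = 83.0 kJ mol⁻¹)
    partner + left-handed substrate → left-handed product (k = 2.31 × 10⁻⁴ M⁻¹ s⁻¹, Ea = 83.0 kJ mol⁻¹)
    (constants at 70 °C)

At 25.0 h, 0.161% of the charged partner is free, with left-handed and right-handed substrate at 11.8% and 12.1% of the charge. In the neighbour flask with 0.36 M of partner, the delivered share of 62.9% puts 31.4% of the charge into product, and that flask holds 35.7% as product of both hands at 25.0 h.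

(The data come from a simulation on assumed constants, and the scatter is random.)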